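**Retrosynthetic overview**
1. Target ⇒ cut the ester C–O bond (Mitsunobu) into a benzylic-O-silyl syn-1,3-diol monoalcohol and O-silyl (Z)-2-(hydroxymethyl)but-2-enoic acid; both silyl ethers come off last.
2. Diol fragment ⇒ syn-β-hydroxy ester ⇒ racemic α-cinnamyl β-keto ester; a ketoreductase dynamic reductive kinetic resolution sets both stereocentres in one step.
3. β-Keto ester ⇒ Tsuji–Trost union of ethyl 3,4-dimethoxybenzoylacetate (acetoveratrone + diethyl carbonate) with 3,4-dimethoxycinnamyl methyl carbonate.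
4. Acid fragment ⇒ (Z)-2-iodobut-2-en-1-ol (crotonaldehyde α-iodination, then reduction) ⇒ stereoretentive Pd carbonylation.
5. No ring is formed: both benzene rings are bought, and the route is acyclic throughout.

Assumption: the ketoreductase is a commercial panel enzyme picked by screening for the (2S,3S)-syn alcohol; only its class is specified.

**Step 1**
Reactants: 1 1-(3,4-dimethoxyphenyl)ethan-1-one; 2 diethyl carbonate
Product: 3 ethyl 3-(3,4-dimethoxyphenyl)-3-oxopropanoate
Conditions: NaH (2.2 equiv), THF, reflux; then 1 M HCl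
Reagents that add atoms: none
Why: Crossed Claisen condensation in which the ketone enolate is C-acylated by the non-enolisable carbonate and irreversible deprotonation of the β-keto ester drives the reaction to completion.

**Step 2**
Reactants: 4 methyl (2E)-3-(3,4-dimethoxyphenyl)prop-2-enoate
Product: 6 (2E)-3-(3,4-dimethoxyphenyl)prop-2-en-1-ol, via 3,4-dimethoxycinnamaldehyde 5 (not isolated)
Conditions: DIBAL-H (2.5 equiv), CH2Cl2, −78 → 0 °C; Rochelle salt work-up
Reagents that add atoms: none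
Why: DIBAL-H 1,2-reduction of a conjugated ester gives the allylic alcohol and leaves the E-alkene untouched.

**Step 3**
Reactants: 6 (2E)-3-(3,4-dimethoxyphenyl)prop-2-en-1-ol
Product: 7 (2E)-3-(3,4-dimethoxyphenyl)prop-2-en-1-yl methyl carbonate
Conditions: ClCO2Me, pyridine, CH2Cl2, 0 °C
Reagents that add atoms: methyl chloroformate `COC(=O)Cl`
Why: O-acylation of the primary allylic alcohol (carbonate formation) installs a leaving group that lets the next step run without added base.

**Step 4**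
Reactants: 3 ethyl 3-(3,4-dimethoxyphenyl)-3-oxopropanoate; 7 (2E)-3-(3,4-dimethoxyphenyl)prop-2-en-1-yl methyl carbonate
Product: 8 ethyl (4E)-2-(3,4-dimethoxybenzoyl)-5-(3,4-dimethoxyphenyl)pent-4-enoate (racemic)
Conditions: Pd(PPh3)4 (2 mol %), THF, 25–40 °C, 3 in 1.3-fold excess
Reagents that add atoms: none
Why: Tsuji–Trost allylic alkylation, in which Pd(0) ionises the carbonate, the released methoxide deprotonates 3, and the soft enolate attacks the unsubstituted terminus of the aryl π-allyl complex to give the linear E product with a deliberately labile α-centre.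

**Step 5**
Reactants: 8 ethyl (4E)-2-(3,4-dimethoxybenzoyl)-5-(3,4-dimethoxyphenyl)pent-4-enoate (racemic)
Product: 9 ethyl (2S,4E)-2-[(S)-(3,4-dimethoxyphenyl)(hydroxy)methyl]-5-(3,4-dimethoxyphenyl)pent-4-enoate
Conditions: ketoreductase (NADPH-dependent alcohol dehydrogenase class), NADP+ (cat.), i-PrOH (15% v/v), KPi buffer pH 7.5, DMSO (10% v/v), 30 °C
Reagents that add atoms: none
Why: Enzymatic dynamic reductive kinetic resolution in which the α-centre racemises through the enol faster than reduction while the ketoreductase reduces only the (2S) epimer by hydride delivery from NADPH to the Re face of the aryl ketone, setting the (2S,3S)-syn pair in one step.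

**Step 6**
Reactants: 9 ethyl (2S,4E)-2-[(S)-(3,4-dimethoxyphenyl)(hydroxy)methyl]-5-(3,4-dimethoxyphenyl)pent-4-enoate
Product: 10 ethyl (2S,4E)-2-[(S)-(3,4-dimethoxyphenyl)(triethylsilyloxy)methyl]-5-(3,4-dimethoxyphenyl)pent-4-enoate
Conditions: TESCl, imidazole, DMAP (cat.), DMF, 0 °C → rt
Reagents that add atoms: chlorotriethylsilane `CC[Si](Cl)(CC)CC`
Why: Silyl ether formation under mild base masks the benzylic alcohol without retro-aldol cleavage or epimerisation at C2.

**Step 7**
Reactants: 10 ethyl (2S,4E)-2-[(S)-(3,4-dimethoxyphenyl)(triethylsilyloxy)methyl]-5-(3,4-dimethoxyphenyl)pent-4-enoate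
Product: 12 (2R,4E)-2-[(S)-(3,4-dimethoxyphenyl)(triethylsilyloxy)methyl]-5-(3,4-dimethoxyphenyl)pent-4-en-1-ol, via silyloxy aldehyde 11 (not isolated)
Conditions: DIBAL-H (3 equiv), CH2Cl2, −78 → −20 °C; Rochelle salt work-up
Reagents that add atoms: none
Why: DIBAL-H ester reduction passes through the aluminium-bound aldehyde, which is reduced at once, so C2 does not epimerise (the descriptor changes from S to R only through CIP priorities) and the silyl ether and styrene survive.

**Step 8**
Reactants: 13 (2E)-but-2-enal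
Product: 14 (2Z)-2-iodobut-2-enal
Conditions: I2, K2CO3, DMAP (20 mol %), THF/H2O 1:1, rt
Reagents that add atoms: iodine `II`
Why: DMAP-catalysed α-iodination of an enal (Baylis–Hillman-type addition, iodination, elimination) gives the thermodynamic isomer with the methyl group trans to the formyl group and cis to iodine.

**Step 9**
Reactants: 14 (2Z)-2-iodobut-2-enal
Product: 15 (2Z)-2-iodobut-2-en-1-ol
Conditions: NaBH4, MeOH, 0 °C
Reagents that add atoms: none
Why: Borohydride 1,2-reduction of the aldehyde leaves the vinyl iodide and its geometry untouched.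

**Step 10**
Reactants: 15 (2Z)-2-iodobut-2-en-1-ol
Product: 16 tert-butyl{[(2Z)-2-iodobut-2-en-1-yl]oxy}dimethylsilane
Conditions: TBSCl, imidazole, CH2Cl2, 0 °C → rt
Reagents that add atoms: tert-butyl(chloro)dimethylsilane `CC(C)(C)[Si](C)(C)Cl`
Why: Silyl protection of the primary alcohol prevents β-lactone formation or self-esterification in the carbonylation and coupling steps.

**Step 11**
Reactants: 16 tert-butyl{[(2Z)-2-iodobut-2-en-1-yl]oxy}dimethylsilane
Product: 17 methyl (2Z)-2-{[(tert-butyldimethylsilyl)oxy]methyl}but-2-enoate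
Conditions: PdCl2(PPh3)2 (3 mol %), CO (1 atm), MeOH, Et3N, DMF, 55 °C
Reagents that add atoms: carbon monoxide `[C-]#[O+]`; methanol `CO`
Why: Pd-catalysed alkoxycarbonylation of a vinyl iodide (oxidative addition, CO insertion, methanolysis) retains the alkene geometry, so the methyl group ends cis to the ester (angelate-type Z).

**Step 12**
Reactants: 17 methyl (2Z)-2-{[(tert-butyldimethylsilyl)oxy]methyl}but-2-enoate
Product: 18 (2Z)-2-{[(tert-butyldimethylsilyl)oxy]methyl}but-2-enoic acid
Conditions: LiOH·H2O, THF/MeOH/H2O 3:1:1, rt; then cold 1 M HCl to pH 4–5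
Reagents that add atoms: lithium hydroxide `[Li+].[OH-]`
Why: Saponification with LiOH at room temperature is mild enough to leave the primary TBS ether and the Z-alkene intact.

**Step 13**
Reactants: 12 (2R,4E)-2-[(S)-(3,4-dimethoxyphenyl)(triethylsilyloxy)methyl]-5-(3,4-dimethoxyphenyl)pent-4-en-1-ol; 18 (2Z)-2-{[(tert-butyldimethylsilyl)oxy]methyl}but-2-enoic acid
Product: 19 (2R,4E)-2-[(S)-(3,4-dimethoxyphenyl)(triethylsilyloxy)methyl]-5-(3,4-dimethoxyphenyl)pent-4-en-1-yl (2Z)-2-{[(tert-butyldimethylsilyl)oxy]methyl}but-2-enoate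
Conditions: PPh3 (1.5 equiv), DIAD (1.5 equiv), THF, 0 °C → rt
Reagents that add atoms: none
Why: Mitsunobu esterification activates the primary alcohol and uses the carboxylate as nucleophile, so the acid is never an acyl electrophile and neither the Z-alkene nor the two stereocentres (the reacting carbon is CH2) can be scrambled.

**Step 14**
Reactants: 19 (2R,4E)-2-[(S)-(3,4-dimethoxyphenyl)(triethylsilyloxy)methyl]-5-(3,4-dimethoxyphenyl)pent-4-en-1-yl (2Z)-2-{[(tert-butyldimethylsilyl)oxy]methyl}but-2-enoate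
Product: 20 (2R,4E)-2-[(S)-(3,4-dimethoxyphenyl)(hydroxy)methyl]-5-(3,4-dimethoxyphenyl)pent-4-en-1-yl (2Z)-2-(hydroxymethyl)but-2-enoate
Conditions: HF·pyridine, pyridine, THF, 0 °C → rt
Reagents that add atoms: none
Why: Fluoride-mediated desilylation under pyridine-buffered conditions cleaves the secondary TES and primary TBS ethers without basic acyl migration, alkene isomerisation or ionisation of the electron-rich benzylic position.

**Compound list**
1 | 1-(3,4-dimethoxyphenyl)ethan-1-one | `CC(=O)c1ccc(OC)c(OC)c1` | starting material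
2 | diethyl carbonate | `CCOC(=O)OCC` | starting material
3 | ethyl 3-(3,4-dimethoxyphenyl)-3-oxopropanoate | `CCOC(=O)CC(=O)c1ccc(OC)c(OC)c1` | intermediate
4 | methyl (2E)-3-(3,4-dimethoxyphenyl)prop-2-enoate | `COC(=O)/C=C/c1ccc(OC)c(OC)c1` | starting material
5 | (2E)-3-(3,4-dimethoxyphenyl)prop-2-enal | `O=C/C=C/c1ccc(OC)c(OC)c1` | intermediate (not isolated)
6 | (2E)-3-(3,4-dimethoxyphenyl)prop-2-en-1-ol | `OC/C=C/c1ccc(OC)c(OC)c1` | intermediate
7 | (2E)-3-(3,4-dimethoxyphenyl)prop-2-en-1-yl methyl carbonate | `COC(=O)OC/C=C/c1ccc(OC)c(OC)c1` | intermediate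
8 | ethyl (4E)-2-(3,4-dimethoxybenzoyl)-5-(3,4-dimethoxyphenyl)pent-4-enoate (racemic) | `CCOC(=O)C(C/C=C/c1ccc(OC)c(OC)c1)C(=O)c1ccc(OC)c(OC)c1` | intermediate
9 | ethyl (2S,4E)-2-[(S)-(3,4-dimethoxyphenyl)(hydroxy)methyl]-5-(3,4-dimethoxyphenyl)pent-4-enoate | `CCOC(=O)[C@@H](C/C=C/c1ccc(OC)c(OC)c1)[C@H](O)c1ccc(OC)c(OC)c1` | intermediate
10 | ethyl (2S,4E)-2-[(S)-(3,4-dimethoxyphenyl)(triethylsilyloxy)methyl]-5-(3,4-dimethoxyphenyl)pent-4-enoate | `CCOC(=O)[C@@H](C/C=C/c1ccc(OC)c(OC)c1)[C@H](O[Si](CC)(CC)CC)c1ccc(OC)c(OC)c1` | intermediate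
11 | (2S,4E)-2-[(S)-(3,4-dimethoxyphenyl)(triethylsilyloxy)methyl]-5-(3,4-dimethoxyphenyl)pent-4-enal | `O=C[C@@H](C/C=C/c1ccc(OC)c(OC)c1)[C@H](O[Si](CC)(CC)CC)c1ccc(OC)c(OC)c1` | intermediate (not isolated)
12 | (2R,4E)-2-[(S)-(3,4-dimethoxyphenyl)(triethylsilyloxy)methyl]-5-(3,4-dimethoxyphenyl)pent-4-en-1-ol | `OC[C@@H](C/C=C/c1ccc(OC)c(OC)c1)[C@H](O[Si](CC)(CC)CC)c1ccc(OC)c(OC)c1` | intermediate
13 | (2E)-but-2-enal | `C/C=C/C=O` | starting material
14 | (2Z)-2-iodobut-2-enal | `C/C=C(\I)C=O` | intermediate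
15 | (2Z)-2-iodobut-2-en-1-ol | `C/C=C(\I)CO` | intermediate
16 | tert-butyl{[(2Z)-2-iodobut-2-en-1-yl]oxy}dimethylsilane | `C/C=C(\I)CO[Si](C)(C)C(C)(C)C` | intermediate
17 | methyl (2Z)-2-{[(tert-butyldimethylsilyl)oxy]methyl}but-2-enoate | `C/C=C(/CO[Si](C)(C)C(C)(C)C)C(=O)OC` | intermediate
18 | (2Z)-2-{[(tert-butyldimethylsilyl)oxy]methyl}but-2-enoic acid | `C/C=C(/CO[Si](C)(C)C(C)(C)C)C(=O)O` | intermediate
19 | (2R,4E)-2-[(S)-(3,4-dimethoxyphenyl)(triethylsilyloxy)methyl]-5-(3,4-dimethoxyphenyl)pent-4-en-1-yl (2Z)-2-{[(tert-butyldimethylsilyl)oxy]methyl}but-2-enoate | `C/C=C(/CO[Si](C)(C)C(C)(C)C)C(=O)OC[C@@H](C/C=C/c1ccc(OC)c(OC)c1)[C@H](O[Si](CC)(CC)CC)c1ccc(OC)c(OC)c1` | intermediate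
20 | (2R,4E)-2-[(S)-(3,4-dimethoxyphenyl)(hydroxy)methyl]-5-(3,4-dimethoxyphenyl)pent-4-en-1-yl (2Z)-2-(hydroxymethyl)but-2-enoate | `C/C=C(/CO)C(=O)OC[C@@H](C/C=C/c1ccc(OC)c(OC)c1)[C@H](O)c1ccc(OC)c(OC)c1` | target

**Totals**
Total step count: 14.
Longest linear sequence: 8 steps (steps 2, 3, 4, 5, 6, 7, 13, 14, from 4 to 20).

**Three steps most likely to fail**

Step 5 (ketoreductase dynamic reduction). The risk is that no panel enzyme accepts the bulky diaryl keto ester 8 with useful syn selectivity. The fallback shrinks the enzyme substrate and builds the styrene afterwards. It sets out from 3, which is C-allylated with allyl bromide (K2CO3, acetone, reflux) to ethyl 2-(3,4-dimethoxybenzoyl)pent-4-enoate F1. The same ketoreductase dynamic reduction on this smaller α-allyl β-keto ester gives ethyl (2S)-2-[(S)-(3,4-dimethoxyphenyl)(hydroxy)methyl]pent-4-enoate F2. E-selective cross-metathesis with 4-ethenyl-1,2-dimethoxybenzene (Grubbs II, CH2Cl2, 40 °C) then installs the aryl group, and the fallback comes back to the route at 9.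

Step 13 (Mitsunobu esterification). The risk is that the β-branched alcohol 12 couples slowly and the acid is diverted to an acylated hydrazine. The fallback switches from alcohol activation to acid activation. It sets out from 18, which with 2,4,6-trichlorobenzoyl chloride and Et3N in toluene gives (2Z)-2-{[(tert-butyldimethylsilyl)oxy]methyl}but-2-enoic 2,4,6-trichlorobenzoic anhydride F3. Alcohol 12 and DMAP are then added at 0 °C to rt (Yamaguchi esterification, kept cold and short to protect the Z-alkene), and the fallback comes back to the route at 19.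

Step 14 (global desilylation). The risk is that freeing the benzylic alcohol from its silyl ether causes acyl migration or benzylic ionisation. The fallback never silylates the benzylic oxygen. It sets out from 9, which LiBH4 (THF, 0 °C → rt) reduces to (1S,2R)-1-(3,4-dimethoxyphenyl)-2-[(2E)-3-(3,4-dimethoxyphenyl)prop-2-en-1-yl]propane-1,3-diol F4. A primary-selective Mitsunobu esterification with 18 (PPh3, DIAD, THF, 0 °C) gives (2R,4E)-2-[(S)-(3,4-dimethoxyphenyl)(hydroxy)methyl]-5-(3,4-dimethoxyphenyl)pent-4-en-1-yl (2Z)-2-{[(tert-butyldimethylsilyl)oxy]methyl}but-2-enoate F5. Only the unhindered primary TBS ether is then removed with TBAF buffered by AcOH (THF, 0 °C), and the fallback comes back to the route at 20.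

**Further compounds**
F1 | step 5 | ethyl 2-(3,4-dimethoxybenzoyl)pent-4-enoate (racemic) | `CCOC(=O)C(CC=C)C(=O)c1ccc(OC)c(OC)c1`
F2 | step 5 | ethyl (2S)-2-[(S)-(3,4-dimethoxyphenyl)(hydroxy)methyl]pent-4-enoate | `CCOC(=O)[C@@H](CC=C)[C@H](O)c1ccc(OC)c(OC)c1`
F3 | step 13 | (2Z)-2-{[(tert-butyldimethylsilyl)oxy]methyl}but-2-enoic 2,4,6-trichlorobenzoic anhydride | `C/C=C(/CO[Si](C)(C)C(C)(C)C)C(=O)OC(=O)c1c(Cl)cc(Cl)cc1Cl`
F4 | step 14 | (1S,2R)-1-(3,4-dimethoxyphenyl)-2-[(2E)-3-(3,4-dimethoxyphenyl)prop-2-en-1-yl]propane-1,3-diol | `OC[C@@H](C/C=C/c1ccc(OC)c(OC)c1)[C@H](O)c1ccc(OC)c(OC)c1`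
F5 | step 14 | (2R,4E)-2-[(S)-(3,4-dimethoxyphenyl)(hydroxy)methyl]-5-(3,4-dimethoxyphenyl)pent-4-en-1-yl (2Z)-2-{[(tert-butyldimethylsilyl)oxy]methyl}but-2-enoate | `C/C=C(/CO[Si](C)(C)C(C)(C)C)C(=O)OC[C@@H](C/C=C/c1ccc(OC)c(OC)c1)[C@H](O)c1ccc(OC)c(OC)c1`
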